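**Plan**

1. Caryophyllane numbering is used: C1 and C9 are the cyclobutane CH atoms, C11 is CMe2, C4(Me)–O and C5 are the dihydropyran ring-fusion atoms, C8 carries the =CH2. The retrosynthesis first cuts O–C4 and C5–CH2 (retro-hetero-Diels–Alder) to give o-quinone methide 23 and (−)-β-caryophyllene 17, then cuts C8–C9 of the nine-membered ring, then C5–C6 and C1–C2.
2. Enabling feature: C8 is an sp2 ring carbon whose only other substituent is the exocyclic methylene, and C9 is a secondary cyclobutane CH. This is the product pattern of a Zweifel olefination, so C8–C9 can be made by a 1,2-shift from boron inside a ten-membered borate (ring contraction 10 → 9) and not by direct nine-ring closure.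
3. Forward order: the cyclobutane is bought as 2,2-dimethylcyclobutanone; the cyclobutene with the C2–C5 arm is built, then the E-iodoalkene, then the C6–C8 bromoalkene arm, then C9–B, then the nine-membered ring (step 8), then the dihydropyran. The trione ring comes from a phloroglucinol by dearomatising C-methylation.
4. Stereochemistry: C1/C9 come from Cu–H hydroboration of the achiral cyclobutene (syn H/B gives the trans ring fusion, the ligand sets the absolute sense) and survive the stereoretentive shift. E-C4=C5 comes from syn carboalumination. C4/C5 come from suprafacial cycloaddition on the ββ-conformer face of 17; this is the weak point, because the more populated βα conformer gives the other diastereomer.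

Key step: step 8

Assumption: the route is written for the DTBM-SEGPHOS enantiomer that directs Cu–H to the cyclobutene face that gives (1S,2R)-13. In the fallback to step 7, (−)-monoisopinocampheylborane is taken to add to the corresponding face of 8; if the sense is the reverse, the borane antipode is used.

**Route**

Step 1
Reactants: 1 2,2-dimethylcyclobutan-1-one
Product: 2 4,4-dimethylcyclobut-1-en-1-yl trifluoromethanesulfonate
Conditions: LDA, THF, −78 °C; PhNTf2, −78 °C to rt
Reagents that add atoms: N-phenylbis(trifluoromethanesulfonimide), O=S(=O)(N(c1ccccc1)S(=O)(=O)C(F)(F)F)C(F)(F)F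
Why: Enol triflate formation: the ketone has α-hydrogens on one side only (the other α-carbon is CMe2), so O-sulfonylation of the lithium enolate should give a single cyclobutenyl triflate.

Step 2
Reactants: 2 4,4-dimethylcyclobut-1-en-1-yl trifluoromethanesulfonate; 3 (4-bromobut-1-yn-1-yl)trimethylsilane
Product: 5 [4-(4,4-dimethylcyclobut-1-en-1-yl)but-1-yn-1-yl]trimethylsilane, via organozinc bromide 4 (not isolated)
Conditions: 3, Zn dust, LiCl, THF, 40 °C; then 2, Pd(PPh3)4 (3 mol%), THF, rt to 40 °C
Reagents that add atoms: none
Why: Negishi coupling: zinc inserts into the primary C–Br bond and Pd(0) joins the alkylzinc to the enol triflate (C1–C2 bond), the silyl cap keeping the alkyne out of the reaction.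

Step 3
Reactants: 5 [4-(4,4-dimethylcyclobut-1-en-1-yl)but-1-yn-1-yl]trimethylsilane
Product: 6 1-(but-3-yn-1-yl)-4,4-dimethylcyclobut-1-ene
Conditions: K2CO3 (cat.), MeOH, rt
Reagents that add atoms: none
Why: Base-catalysed protodesilylation of the alkynylsilane frees the terminal alkyne needed for carbometalation.

Step 4
Reactants: 6 1-(but-3-yn-1-yl)-4,4-dimethylcyclobut-1-ene
Product: 8 1-[(3E)-4-iodo-3-methylbut-3-en-1-yl]-4,4-dimethylcyclobut-1-ene, via alkenylalane 7 (not isolated)
Conditions: Me3Al, Cp2ZrCl2 (20 mol%), CH2Cl2, 0 °C to rt; then I2, THF, −30 to 0 °C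
Reagents that add atoms: trimethylaluminium, C[Al](C)C; iodine, II
Why: Zirconium-catalysed carboalumination adds Me and Al syn across the terminal alkyne (Al on the terminal carbon) and iodinolysis proceeds with retention, which fixes the E geometry of the future C4=C5 bond; the trisubstituted cyclobutene is not a substrate for carboalumination.

Step 5
Reactants: 9 3-bromobut-3-en-1-ol
Product: 10 2-bromo-4-iodobut-1-ene
Conditions: PPh3, I2, imidazole, CH2Cl2, 0 °C to rt
Reagents that add atoms: iodine, II
Why: Appel iodination of the primary alcohol (SN2 on the alkoxyphosphonium ion) leaves the bromoalkene untouched.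

Step 6
Reactants: 8 1-[(3E)-4-iodo-3-methylbut-3-en-1-yl]-4,4-dimethylcyclobut-1-ene; 10 2-bromo-4-iodobut-1-ene
Product: 12 1-[(3E)-7-bromo-3-methylocta-3,7-dien-1-yl]-4,4-dimethylcyclobut-1-ene, via organozinc iodide 11 (not isolated)
Conditions: 10, Zn dust, LiCl, THF, rt; then 8, Pd(PPh3)4 (3 mol%), THF, rt
Reagents that add atoms: none
Why: Negishi coupling: zinc inserts only into the C(sp3)–I bond, and Pd(PPh3)4 at room temperature should engage the E-iodoalkene much faster than the 2-bromoalkene, with retention of the E geometry (C5–C6 bond).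

Step 7
Reactants: 12 1-[(3E)-7-bromo-3-methylocta-3,7-dien-1-yl]-4,4-dimethylcyclobut-1-ene
Product: 13 2-[(1S,2R)-2-[(3E)-7-bromo-3-methylocta-3,7-dien-1-yl]-3,3-dimethylcyclobutyl]-4,4,5,5-tetramethyl-1,3,2-dioxaborolane
Conditions: CuCl (5 mol%), DTBM-SEGPHOS (5.5 mol%; the enantiomer that gives 1S,2R), KOtBu (10 mol%), HBpin (1.1 equiv), THF, 0 °C to rt
Reagents that add atoms: pinacolborane, CC1(C)OBOC1(C)C
Why: Copper hydride-catalysed enantioselective hydroboration: syn hydrocupration of the strained trisubstituted cyclobutene puts H on the fully substituted carbon and Cu on the CH carbon, and σ-bond metathesis with HBpin retains configuration, so boron and the side chain end up trans while the ligand selects the enantiotopic face (sets C1 and C9); the unstrained trisubstituted alkene is inert and the bromoalkene should react more slowly.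

Step 8
Reactants: 13 2-[(1S,2R)-2-[(3E)-7-bromo-3-methylocta-3,7-dien-1-yl]-3,3-dimethylcyclobutyl]-4,4,5,5-tetramethyl-1,3,2-dioxaborolane
Product: 17 (−)-β-caryophyllene, via vinyllithium 14 (not isolated), via cyclic lithium borate 15 (not isolated), via β-iodo boronic ester 16 (not isolated)
Conditions: t-BuLi (2.05 equiv), THF/Et2O, −100 to −78 °C, 2 mM; I2, MeOH/THF, −78 °C; NaOMe, MeOH, −78 °C to rt
Reagents that add atoms: none
Why: Proposed new method: Br–Li exchange on the 2-bromoalkene (expected to outrun t-BuLi addition to the hindered secondary boronate at −100 °C, as in Parham cyclisations) gives vinyllithium 14, whose only electrophile is its own boron, so it closes the ten-membered borate 15; iodine then forms the iodonium ion of the electron-rich vinyl borate and triggers the anti-periplanar 1,2-shift of the cyclobutyl carbon C9 from boron to C8, and methoxide finally causes anti elimination of boron and iodide to leave the exocyclic methylene. The closest known reaction type is the intermolecular Zweifel olefination of secondary boronic esters with α-substituted vinyllithiums to 1,1-disubstituted alkenes. Mode of closure: a ten-membered closure at boron (ate formation, in competition only with oligomeric borates, which high dilution suppresses), followed by ring contraction 10 → 9 through the suprafacial 1,2-metallate shift, so that no direct nine-membered C–C closure is needed. No new stereocentre survives: the shift is stereoretentive at the migrating carbon, so the trans relation fixed in step 7 becomes 1R,9S of 17, and the transient C8 centre of 16 is destroyed in the elimination. Selectivity: cyclobutyl is the only carbon ligand that can migrate (the others are the pinacol oxygens), the isolated E-trisubstituted alkene does not react with iodine at −78 °C, and the strongly exothermic migration should pay for the strain of the E-cyclononene.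

Step 9
Reactants: 18 2-methyl-1-(2,4,6-trihydroxyphenyl)propan-1-one
Product: 21 norflavesone, via monomethyl phenol 19 (not isolated), via dimethyl phenol 20 (not isolated)
Conditions: NaOMe (3.3 equiv), MeI (3.1 equiv), MeOH, 0 °C to rt
Reagents that add atoms: iodomethane, CI
Why: Exhaustive C-methylation of the acylphloroglucinol phenolate, in which the third methyl group enters at an already methylated carbon and dearomatises the ring (alkylative dearomatisation).

Step 10
Reactants: 17 (−)-β-caryophyllene; 21 norflavesone
Product: 24 target, via TEMPO adduct 22 (not isolated), via o-quinone methide 23 (not isolated)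
Conditions: 21 (1.5 equiv), TEMPO, Ag2O, PhMe, rt; then 60 °C
Reagents that add atoms: none
Why: Ag2O/TEMPO oxidation of the ring methyl group gives o-quinone methide 23, which should add to the strained E-C4=C5 alkene in an inverse-electron-demand hetero-Diels–Alder reaction with O going to the tertiary C4; suprafacial addition turns the E geometry into the trans ring fusion, and attack on the exposed face of the ββ conformer of 17 gives 4S,5R, while the more populated βα conformer gives the 4R,5S diastereomer, so a separable mixture is expected in which the target may be the smaller part.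

**Compound list**

1 | 2,2-dimethylcyclobutan-1-one | CC1(C)CCC1=O | starting material
2 | 4,4-dimethylcyclobut-1-en-1-yl trifluoromethanesulfonate | CC1(C)CC=C1OS(=O)(=O)C(F)(F)F | intermediate
3 | (4-bromobut-1-yn-1-yl)trimethylsilane | C[Si](C)(C)C#CCCBr | starting material
4 | [4-(trimethylsilyl)but-3-yn-1-yl]zinc bromide | C[Si](C)(C)C#CCC[Zn]Br | intermediate
5 | [4-(4,4-dimethylcyclobut-1-en-1-yl)but-1-yn-1-yl]trimethylsilane | CC1(C)CC=C1CCC#C[Si](C)(C)C | intermediate
6 | 1-(but-3-yn-1-yl)-4,4-dimethylcyclobut-1-ene | CC1(C)CC=C1CCC#C | intermediate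
7 | [(1E)-4-(4,4-dimethylcyclobut-1-en-1-yl)-2-methylbut-1-en-1-yl]dimethylalumane | CC1(C)CC=C1CC/C(C)=C/[Al](C)C | intermediate
8 | 1-[(3E)-4-iodo-3-methylbut-3-en-1-yl]-4,4-dimethylcyclobut-1-ene | CC1(C)CC=C1CC/C(C)=C/I | intermediate
9 | 3-bromobut-3-en-1-ol | OCCC(Br)=C | starting material
10 | 2-bromo-4-iodobut-1-ene | ICCC(Br)=C | intermediate
11 | (3-bromobut-3-en-1-yl)zinc iodide | I[Zn]CCC(Br)=C | intermediate
12 | 1-[(3E)-7-bromo-3-methylocta-3,7-dien-1-yl]-4,4-dimethylcyclobut-1-ene | CC1(C)CC=C1CC/C(C)=C/CCC(Br)=C | intermediate
13 | 2-[(1S,2R)-2-[(3E)-7-bromo-3-methylocta-3,7-dien-1-yl]-3,3-dimethylcyclobutyl]-4,4,5,5-tetramethyl-1,3,2-dioxaborolane | CC1(C)OB(OC1(C)C)[C@H]2CC(C)(C)[C@@H]2CC/C(C)=C/CCC(Br)=C | intermediate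
14 | vinyllithium: 13 with Li in place of Br on C8 | CC1(C)OB(OC1(C)C)[C@H]2CC(C)(C)[C@@H]2CC/C(C)=C/CCC([Li])=C | intermediate
15 | cyclic lithium borate: pinacolato-boron bridges C8 (=CH2) and C9 in a ten-membered ring that holds the E-C4=C5 alkene | [Li+].C=C1CC/C=C(C)/CC[C@@H]2[C@H](CC2(C)C)[B-]13OC(C)(C)C(C)(C)O3 | intermediate
16 | β-iodo boronic ester: nine-membered ring closed, C8 carries Bpin and CH2I (C8 configuration undefined, lost in the elimination) | ICC1(B3OC(C)(C)C(C)(C)O3)CC/C=C(C)/CC[C@@H]2[C@@H]1CC2(C)C | intermediate
17 | (−)-β-caryophyllene, (1R,4E,9S)-4,11,11-trimethyl-8-methylidenebicyclo[7.2.0]undec-4-ene | C=C1CC/C=C(C)/CC[C@@H]2[C@@H]1CC2(C)C | intermediate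
18 | 2-methyl-1-(2,4,6-trihydroxyphenyl)propan-1-one | CC(C)C(=O)c1c(O)cc(O)cc1O | starting material
19 | 2-methyl-1-(2,4,6-trihydroxy-3-methylphenyl)propan-1-one | CC(C)C(=O)c1c(O)cc(O)c(C)c1O | intermediate
20 | 2-methyl-1-(2,4,6-trihydroxy-3,5-dimethylphenyl)propan-1-one | CC(C)C(=O)c1c(O)c(C)c(O)c(C)c1O | intermediate
21 | norflavesone, 3,5-dihydroxy-4,6,6-trimethyl-2-(2-methylpropanoyl)cyclohexa-2,4-dien-1-one (enol form of the 1,3,5-trione) | CC1=C(O)C(C)(C)C(=O)C(C(=O)C(C)C)=C1O | intermediate
22 | TEMPO adduct of 21 at the methyl-bearing ring carbon | CC1(ON2C(C)(C)CCCC2(C)C)C(=O)C(C)(C)C(=O)C(C(=O)C(C)C)=C1O | intermediate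
23 | o-quinone methide, 5-hydroxy-2,2-dimethyl-6-methylidene-4-(2-methylpropanoyl)cyclohex-4-ene-1,3-dione | C=C1C(=O)C(C)(C)C(=O)C(C(=O)C(C)C)=C1O | intermediate
24 | target: dihydropyran-fused caryophyllane (1R,4S,5R,9S; O on C4, CH2 on C5) carrying the enolised 2-methylpropanoyl dimethylcyclohexanedione ring | C=C1CC[C@@H]2CC3=C(O[C@@]2(C)CC[C@@H]2[C@@H]1CC2(C)C)C(C)(C)C(=O)C(C(=O)C(C)C)=C3O | target

**Count and risks**

Total step count: 10. Longest linear sequence: 8 steps (1, 2, 3, 4, 6, 7, 8, 10).

Steps most likely to fail:

1. Step 8 (Proposed new method). Possible failures are addition of t-BuLi to boron before the halogen–lithium exchange, loss of the vinyllithium to intermolecular (oligomeric) borate formation, or a ring contraction that is too slow against the strain of the E-cyclononene. The fallback uses known chemistry, sets out from 13 and comes back at 17. Treatment of 13 with KHF2 in aqueous methanol should give the potassium trifluoroborate F1. A palladium-catalysed intramolecular Suzuki–Miyaura coupling of this secondary cyclobutyl trifluoroborate with its own alkenyl bromide (Pd(OAc)2, RuPhos, Cs2CO3, toluene/water, 95 °C, slow addition) should then form C8–C9 with retention at C9 and give 17.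

2. Step 10. The cycloaddition may show poor or adverse facial selectivity, because the more populated βα conformer of 17 leads to the 4R,5S diastereomer and the target comes from the ββ conformer. The fallback changes the order of events, sets out from 13 and comes back at 24. The oxidative hetero-Diels–Alder reaction of 21 (via 22 and 23) is run on the acyclic E-alkene of 13, where no ring conformer biases the faces. It should give the seco-adduct F2 and its C4,C5-diastereomer F3 in comparable amounts. KHF2 converts them to the trifluoroborates F4 and F5. Palladium-catalysed intramolecular Suzuki–Miyaura coupling (on the caesium triketonates) then closes C8–C9 across a trans-disubstituted dihydropyran, which is less strained than the E-alkene, and should give 24 together with its 4R,5S diastereomer F6. The two are separated at this rigid tetracyclic stage.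

3. Step 7. Copper hydride may also hydrocuprate the bromoalkene (with loss of bromide), and the regiochemistry or facial selectivity on the cyclobutene may be insufficient. The fallback moves the hydroboration to an earlier stage and uses a stoichiometric chiral borane; it sets out from 8 and comes back at 13. Hydroboration of 8, in which the only other alkene is the deactivated iodoalkene, with (−)-monoisopinocampheylborane should give the isopinocampheyl cyclobutyl borane F7. Excess acetaldehyde releases α-pinene and gives the diethyl boronate F8, and pinacol gives the pinacol boronate F9. Negishi coupling of F9 with organozinc 11 under the conditions of step 6 returns to 13.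

Further compounds
F1 | step 8 | potassium [(1S,2R)-2-[(3E)-7-bromo-3-methylocta-3,7-dien-1-yl]-3,3-dimethylcyclobutyl]trifluoroborate | [K+].F[B-](F)(F)[C@H]1CC(C)(C)[C@@H]1CC/C(C)=C/CCC(Br)=C
F2 | step 10 | seco-adduct, 4S,5R dihydropyran with the C8 bromoalkene arm and the C9 pinacol boronate | C=C(Br)CC[C@@H]1CC2=C(O[C@@]1(C)CC[C@@H]1[C@@H](B3OC(C)(C)C(C)(C)O3)CC1(C)C)C(C)(C)C(=O)C(C(=O)C(C)C)=C2O
F3 | step 10 | 4R,5S diastereomer of F2 | C=C(Br)CC[C@H]1CC2=C(O[C@]1(C)CC[C@@H]1[C@@H](B3OC(C)(C)C(C)(C)O3)CC1(C)C)C(C)(C)C(=O)C(C(=O)C(C)C)=C2O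
F4 | step 10 | potassium trifluoroborate of F2 | [K+].C=C(Br)CC[C@@H]1CC2=C(O[C@@]1(C)CC[C@@H]1[C@@H]([B-](F)(F)F)CC1(C)C)C(C)(C)C(=O)C(C(=O)C(C)C)=C2O
F5 | step 10 | potassium trifluoroborate of F3 | [K+].C=C(Br)CC[C@H]1CC2=C(O[C@]1(C)CC[C@@H]1[C@@H]([B-](F)(F)F)CC1(C)C)C(C)(C)C(=O)C(C(=O)C(C)C)=C2O
F6 | step 10 | 4R,5S diastereomer of 24 | C=C1CC[C@H]2CC3=C(O[C@]2(C)CC[C@@H]2[C@@H]1CC2(C)C)C(C)(C)C(=O)C(C(=O)C(C)C)=C3O
F7 | step 7 | isopinocampheyl[(1S,2R)-2-[(3E)-4-iodo-3-methylbut-3-en-1-yl]-3,3-dimethylcyclobutyl]borane | C[C@H]1[C@H](B[C@H]3CC(C)(C)[C@@H]3CC/C(C)=C/I)C[C@@H]2C[C@H]1C2(C)C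
F8 | step 7 | diethyl [(1S,2R)-2-[(3E)-4-iodo-3-methylbut-3-en-1-yl]-3,3-dimethylcyclobutyl]boronate | CCOB(OCC)[C@H]1CC(C)(C)[C@@H]1CC/C(C)=C/I
F9 | step 7 | 2-[(1S,2R)-2-[(3E)-4-iodo-3-methylbut-3-en-1-yl]-3,3-dimethylcyclobutyl]-4,4,5,5-tetramethyl-1,3,2-dioxaborolane | CC1(C)OB(OC1(C)C)[C@H]2CC(C)(C)[C@@H]2CC/C(C)=C/I
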